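Which flask ends with more target, alder or larch, and how much does each hold? Watch the substrate as well as the target.

- the flask that ends with the higher amount of target, in percent of the substrate charged, or "neither" when 2 percentage points or less lies between them (alder / larch / neither)
- final target, as a percentage of the substrate charged, in alder
- final target, as a percentage of the substrate charged, in larch

all flasks: substrate 0.80 M
- south-east: reagent 0.30 M; temperature −30 °C; run made earlier
- south-west: reagent 1.2 M; temperature −8 °C; run made earlier
- alder: reagent 0.760 M; temperature 0 °C; time 30 h
- larch: reagent 0.250 M; temperature −40 °C; time 50 h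

| run | time / h | target / % |
|---|---|---|
| south-east | 6.00 | 0.6 |
| south-east | 20.0 | 0 |
| south-east | 40.0 | 0.2 |
| south-east | 72.0 | 0.5 |
| south-west | 3.00 | 2.0 |
| south-west | 6.00 | 2.8 |
| south-west | 10.0 | 3.3 |
| south-west | 12.0 | 4.1 |
| south-west | 15.0 | 5.3 |

(scatter of a reading: 0.5 percentage points)



The south-east run reads 0.5 % after 72.0 h, against a scatter of 0.5 percentage points, so its rate of 6.94 × 10⁻⁵ /h is rough. The south-west run reads 5.3 % after 15.0 h, a rate of 0.00353 /h. Dividing one rate by the other removes time and leaves a rough reading of 50.9. But those runs changed temperature and reagent together, so two chemists read that ratio differently.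

The first takes the rate as proportional to c(reagent). The reagent then claims a factor of 4.00, leaving 12.7 for temperature, an activation energy of 62.0 kJ/mol. Alder's rate comes to 0.00510 /h, and a straight line over 30 h gives 15.3 %.

The second calls the reagent a bystander, so temperature claims the whole ratio, an activation energy of 95.7 kJ/mol. This gives the target constant of alder, the apparent first-order rate constant for substrate becoming target, 0.0126 /h. Over 30 h the constant times the time comes to 0.378, so the second prefers the first-order curve to a straight line and gets 31.5 %.

In larch the views give 0.0777 % and 0.0455 %, less than 2 points apart, so the first view serves equally well there. These two runs do not separate the views, but I commit to the second, which assumes less about the reagent.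

The forecast, on the first side with figures of its own, names alder, with 14 % in alder and 0.1 % in larch, “assuming first order” in reagent.

Alder ends at 26.5 % and larch at 0.0319 %, so alder holds more. Changing the reagent by itself from the south-east run to alder's amount gives 0.404 % against 0.404 %, as the second view's bystander has it. Its curve stands 5 points above alder, and the first view's line 11 points below. Watch the substrate: alder keeps 24 % at 30.0 h, an average loss constant of 0.0477 /h over that time, which is 3.79 times the target constant as read from the runs.

    substrate → target (k = 0.0153 /h, Ea = 103 kJ/mol)
    substrate ⇌ intermediate A (K = 1.90, k = 0.0507 /h, Ea = 94.0 kJ/mol, ΔH = −16.0 kJ/mol)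
    intermediate A ⇌ intermediate B (K = 0.190, k = 0.0546 /h, Ea = 91.0 kJ/mol, ΔH = −3.00 kJ/mol)
    intermediate A ⇌ intermediate C (K = 0.410, k = 0.0176 /h, Ea = 97.0 kJ/mol, ΔH = 37.0 kJ/mol)
    intermediate B ⇌ intermediate D (K = 8.86, k = 0.0862 /h, Ea = 85.0 kJ/mol, ΔH = −7.00 kJ/mol)
    intermediate C → target (k = 0.0255 /h, Ea = 92.0 kJ/mol)
    intermediate B → target (k = 0.0142 /h, Ea = 95.0 kJ/mol)
    (constants at 0 °C)

For the neighbour flask, alder's charge and temperature read at 20 h, the target constant gives 22.3 %. The computed result is 20.0 %.

The readings stem from a simulated flask on assumed constants; the scatter is artificial.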